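**Retrosynthetic overview**
1. Target 11 comes from bicyclic enol ether 9. Hydroboration–oxidation of C1=C8 installs C1–OH and C8H2, and the aryl acetate is lost in the same work-up.
2. 9 comes from the acyclic 1,6-enyne 7 in one flask. Gold-carbene formation and O-transfer make C1–C5 and C1–C6 (THF ring A plus a cyclopropane), then C1–C6 is exchanged for C6–O7 (ring B).
3. 7 comes from rac-propargylic acetate 4 and cinnamyl alcohol 6. The C2–O3 bond is made by enantioconvergent Cu-catalysed propargylic etherification. C2 is the only catalyst-set centre and relays to C5/C6, then C1.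
4. 4 comes from vanillin, ethynylmagnesium bromide and Ac2O. 6 comes from methyl 3,4-dimethoxycinnamate.
5. Ring order: ring A and the cyclopropane form together, then the cyclopropane expands to ring B. No ring is formed afterwards.

Atom labels follow the 3,7-dioxabicyclo[3.3.0]octane numbering of the target: C1 = C–OH, C2 = CH–guaiacyl, O3, C4H2, C5 = CH, C6 = CH–veratryl, O7, C8H2.

Assumption: (R,R)-Ph-pybox is taken to deliver (S)-7. If the sense of induction is the opposite, the equally available (S,S)-ligand is used and nothing else changes.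

**Step 1**
Reactants: 1 vanillin (4-hydroxy-3-methoxybenzaldehyde); 2 ethynylmagnesium bromide
Product: 4 rac-4-(1-acetoxyprop-2-yn-1-yl)-2-methoxyphenyl acetate, via magnesium alkoxide-phenoxide 3 (not isolated)
Conditions: 2 (2.6 equiv, 0.5 M), THF, 0 °C to rt; then Ac2O (3.5 equiv), DMAP (5 mol %), 0 °C to rt
Reagents that add atoms: acetic anhydride, CC(=O)OC(C)=O
Why: Grignard 1,2-addition to the aldehyde follows sacrificial deprotonation of the phenol, and double O-acetylation of the dianion in the same flask mirrors the sequence that turns vanillin and vinylmagnesium bromide into 1'-acetoxyeugenol acetate; the carbinol centre is deliberately racemic because step 3 is enantioconvergent.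

**Step 2**
Reactants: 5 methyl (E)-3-(3,4-dimethoxyphenyl)acrylate
Product: 6 (E)-3-(3,4-dimethoxyphenyl)prop-2-en-1-ol
Conditions: DIBAL-H (2.3 equiv), CH2Cl2, −78 to 0 °C; Rochelle salt
Reagents that add atoms: none
Why: DIBAL-H 1,2-reduction of an α,β-unsaturated ester gives the allylic alcohol with the E-alkene retained, and no stereocentre is formed.

**Step 3**
Reactants: 4 rac-diacetate; 6 (E)-3,4-dimethoxycinnamyl alcohol (2 equiv, excess recovered)
Product: 7 4-[(1S)-1-{[(2E)-3-(3,4-dimethoxyphenyl)prop-2-en-1-yl]oxy}prop-2-yn-1-yl]-2-methoxyphenyl acetate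
Conditions: CuOTf·½C6H6 (5 mol %), (R,R)-Ph-pybox (10 mol %), iPr2NEt (1.2 equiv), THF, −10 °C, Ar
Reagents that add atoms: none
Why: In this copper-catalysed asymmetric propargylic etherification both enantiomers of 4 lose acetate to one achiral Cu-allenylidene, and the pybox pocket lets the primary alcohol attack one face of the propargylic carbon, which sets C2 as S (the same spatial arrangement as 2R in the target); the aryl acetate is untouched by amine base at low temperature.

**Step 4 (key step)**
Reactants: 7 (S)-1,6-enyne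
Product: 9 (2R,5R,6S)-2-(4-acetoxy-3-methoxyphenyl)-6-(3,4-dimethoxyphenyl)-3,7-dioxabicyclo[3.3.0]oct-1(8)-ene, via cyclopropanecarbaldehyde 8 (not isolated)
Conditions: IPrAuCl/AgSbF6 (5 mol % each), Ph2SO (2.5 equiv), 4 Å MS, CH2Cl2, 23 °C; then Sc(OTf)3 (5 mol %), 0 °C; Et3N quench; Et3N-deactivated silica
Reagents that add atoms: diphenyl sulfoxide, O=S(c1ccccc1)c1ccccc1
Why: Proposed new method: 5-exo-dig attack of the E-styrene on the Au-activated terminal alkyne gives an exo-cyclopropyl gold carbene that Ph2SO oxidises to aldehyde 8 (known Au(I)/sulfoxide oxidative 1,6-enyne cycloisomerisation, stereospecific for the E-alkene, with the C2 aryl anti to the new cyclopropane so that C2 fixes C5), and the Lewis acid then drives a Cloke–Wilson rearrangement of this donor–acceptor cyclopropane (C1–C6 heterolysis to a dimethoxybenzyl cation/enolate pair, then least-motion O-closure that places the aryl at C6 trans to C4, i.e. exo); telescoping these two known reaction types in one flask is the new element, and the electron-poor acetoxyaryl group at C2 suppresses ionisation of C2–O3.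

**Step 5**
Reactants: 9 bicyclic enol ether
Product: 11 (1S,2R,5R,6S)-6-(3,4-dimethoxyphenyl)-2-(4-hydroxy-3-methoxyphenyl)-3,7-dioxabicyclo[3.3.0]octan-1-ol (target CNP0141816.1), via tertiary alkylborane 10 (not isolated)
Conditions: BH3·THF (2.5 equiv), THF, 0 °C to rt; then 3 M NaOH, 30 % H2O2, 0 °C to rt; NH4Cl to pH 7
Reagents that add atoms: borane–THF, B.C1CCOC1 (boron in 10 only); hydrogen peroxide, OO
Why: In this enol-ether (glycal-type) hydroboration–oxidation both the ring oxygen O7 and the allylic C2–O3 bond direct boron to C1 and hydride to C8, syn addition from the face carrying H-5 (the only one leading to the cis-fused bicycle) sets C1, oxidation proceeds with retention, and the alkaline peroxide also saponifies the aryl acetate.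

**Compound list**
1 | vanillin | O=Cc1ccc(O)c(OC)c1 | starting material
2 | ethynylmagnesium bromide | C#C[Mg]Br | starting material
3 | bis(bromomagnesium) alkoxide-phenoxide of 1-(4-hydroxy-3-methoxyphenyl)prop-2-yn-1-ol (racemic) | C#CC(O[Mg]Br)c1ccc(O[Mg]Br)c(OC)c1 | intermediate (not isolated)
4 | rac-4-(1-acetoxyprop-2-yn-1-yl)-2-methoxyphenyl acetate | C#CC(OC(C)=O)c1ccc(OC(C)=O)c(OC)c1 | intermediate
5 | methyl (E)-3-(3,4-dimethoxyphenyl)acrylate | COC(=O)/C=C/c1ccc(OC)c(OC)c1 | starting material
6 | (E)-3-(3,4-dimethoxyphenyl)prop-2-en-1-ol | OC/C=C/c1ccc(OC)c(OC)c1 | intermediate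
7 | (S)-propargyl cinnamyl ether (1,6-enyne) | C#C[C@H](OC/C=C/c1ccc(OC)c(OC)c1)c1ccc(OC(C)=O)c(OC)c1 | intermediate
8 | (1R,2R,5R,6S)-2-(4-acetoxy-3-methoxyphenyl)-6-(3,4-dimethoxyphenyl)-3-oxabicyclo[3.1.0]hexane-1-carbaldehyde (C6 aryl cis to CHO and H-5; C2 aryl anti to the cyclopropane) | O=C[C@@]12[C@@H](c3ccc(OC(C)=O)c(OC)c3)OC[C@@H]1[C@H]2c1ccc(OC)c(OC)c1 | intermediate (not isolated)
9 | (2R,5R,6S)-2-(4-acetoxy-3-methoxyphenyl)-6-(3,4-dimethoxyphenyl)-3,7-dioxabicyclo[3.3.0]oct-1(8)-ene | C1=C2[C@@H](c3ccc(OC(C)=O)c(OC)c3)OC[C@@H]2[C@@H](c2ccc(OC)c(OC)c2)O1 | intermediate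
10 | C1-boryl cis-fused bicycle (BH2 on the convex face, cis to H-5 and to both aryl groups) | COc1cc([C@H]2OC[C@@H]3[C@@H](c4ccc(OC)c(OC)c4)OC[C@]23B)ccc1OC(C)=O | intermediate (not isolated)
11 | (1S,2R,5R,6S)-6-(3,4-dimethoxyphenyl)-2-(4-hydroxy-3-methoxyphenyl)-3,7-dioxabicyclo[3.3.0]octan-1-ol | COc1cc([C@H]2OC[C@@H]3[C@@H](c4ccc(OC)c(OC)c4)OC[C@]23O)ccc1O | target

**Step count**
- Total steps: 5.
- Longest linear sequence: 4 (1 → 4 → 7 → 9 → 11).

**Steps most likely to fail**

*Step 4.*
- The enyne may enter the 6-endo manifold.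
- The carbene may attack the C2 aryl ring instead of being oxidised.
- The ring expansion may stall, or overrun into a Ferrier-type shift of O3 from C2 to C8.

The fallback sets out from 7 and comes back at 11. Cationic gold in wet dioxane (Ph3PAuCl/AgSbF6, dioxane–H2O, rt) diverts the same 5-exo intermediate into a hydroxycyclisation. This gives the 3-methylenetetrahydrofuran carbinol F1 by anti addition across the E-alkene. OsO4/NMO dihydroxylates the exocyclic methylene to the triol F2. The isomer with C1–OH trans to the C5 side chain is the productive one and is separated. Catalytic CSA in CH2Cl2 at 0 °C ionises the dimethoxybenzylic C6–OH, and the C8 hydroxyl closes ring B with the aryl exo, giving the O-acetyl target F3. K2CO3/MeOH then gives 11.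

*Step 5.*
- Boron must bond to a fully substituted carbon next to an aryl-bearing centre.
- The resulting borane is β-alkoxy on two sides, so wrong regiochemistry or elimination is possible.

The fallback sets out from 9 and comes back at 11. DMDO (acetone/CH2Cl2, −40 °C) epoxidises the enol ether from the convex face to the 1,8-epoxide F4. After evaporation, LiBHEt3 (THF, −78 to 0 °C) delivers hydride to the acetal-type carbon C8. This frees the C1 alkoxide, cleaves the aryl acetate in the same pot and gives 11.

*Step 3.*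
- A bulky, sensitive allylic alcohol used in only 2 equiv may give low conversion or modest ee.
- Some acetyl transfer from the aryl acetate is possible.

The fallback sets out from 1, also uses 6, and comes back at 7.
- Ac2O/pyridine gives vanillin acetate F5.
- Zinc–ProPhenol-catalysed addition of trimethylsilylacetylene (Me2Zn, toluene, 4 °C, ligand antipode chosen for this carbinol) gives the (R)-silylpropargylic alcohol F6.
- Alcohol 6 is converted with CBr4/PPh3 into 3,4-dimethoxycinnamyl bromide F7, which is used crude.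
- Ag2O (CH2Cl2, 4 Å MS, dark) joins F6 and F7 to the silyl enyne F8 without touching the carbinol centre.
- TBAF buffered with AcOH (THF, 0 °C) removes the silyl group and gives 7.

**Further compounds**
F1 | step 4 | 3-methylenetetrahydrofuran carbinol from hydroxycyclisation of 7 | C=C1[C@@H](c2ccc(OC(C)=O)c(OC)c2)OC[C@@H]1[C@@H](O)c1ccc(OC)c(OC)c1
F2 | step 4 | triol from dihydroxylation of F1 (C1–OH trans to the C5 side chain) | OC[C@]1(O)[C@@H](c2ccc(OC(C)=O)c(OC)c2)OC[C@@H]1[C@@H](O)c1ccc(OC)c(OC)c1
F3 | step 4 | O-acetyl derivative of target 11 | COc1cc([C@H]2OC[C@@H]3[C@@H](c4ccc(OC)c(OC)c4)OC[C@]23O)ccc1OC(C)=O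
F4 | step 5 | 1,8-epoxide of 9 (oxygen on the convex face) | CC(=O)Oc1ccc(cc1OC)[C@H]1OC[C@@H]2[C@@H](c3ccc(OC)c(OC)c3)O[C@H]3O[C@@]123
F5 | step 3 | vanillin acetate | CC(=O)Oc1ccc(C=O)cc1OC
F6 | step 3 | 4-[(1R)-1-hydroxy-3-(trimethylsilyl)prop-2-yn-1-yl]-2-methoxyphenyl acetate | C[Si](C)(C)C#C[C@H](O)c1ccc(OC(C)=O)c(OC)c1
F7 | step 3 | (E)-3,4-dimethoxycinnamyl bromide | BrC/C=C/c1ccc(OC)c(OC)c1
F8 | step 3 | C-trimethylsilyl derivative of enyne 7 | C[Si](C)(C)C#C[C@H](OC/C=C/c1ccc(OC)c(OC)c1)c1ccc(OC(C)=O)c(OC)c1
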